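## Analysis of the target

allo-Pertusaric acid 20 is a fully substituted γ-butyrolactone, numbered here O1, C2 (lactone carbonyl), C3 (exocyclic methylene), C4 (free carboxylic acid) and C5 (14-oxopentadecyl chain). There are only two stereocentres, C4 and C5, both S and adjacent, with the carboxyl and the chain on the same face of the ring; this cis arrangement is the less stable one for a paraconic acid. The sensitive groups are the α-methylene lactone (a Michael acceptor whose double bond can move into the ring by loss of C4–H), the C4 centre (α to a carboxyl, with the lactone oxygen as a β-leaving group) and the remote methyl ketone, which must be masked whenever carbanions are present. The chain has no stereochemistry and only this one ketone, so it is a matter of carbon count. The difficulty lies in the ring: absolute configuration, the contra-thermodynamic cis relationship, and late introduction of the methylene next to an epimerisable centre. The plan rests on one observation: the ring O1–C2–C3–C4–C5 with a carboxyl at C4 is the γ-lactone 10 of natural (2R,3S)-isocitric acid 9. Its two stereocentres map atom for atom onto C5 and C4 with the cis relationship and the correct absolute sense, and its second carboxyl sits on C5 exactly where the first chain carbon belongs, so both stereocentres can be bought and the synthesis reduces to turning one specific carboxyl into a C15 chain and adding one carbon at C3.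

## Retrosynthetic reasoning

20 ⇒ 19. The methyl ketone is unmasked last. It stays as a dioxolane because the chain is attached with a basic ylide and the methylene is introduced through a lactone enolate; a free methyl ketone would react in both operations. The forward step is a mild acidic hydrolysis that must leave the α-methylene lactone alone.

19 ⇒ 18 ⇒ 17. The C3=CH2 bond is cut next, since the methylene lactone is the most fragile function and should be present for one step only. Retron: a carboxyl on C3, as in 18, placed there by carboxylation of the lactone enolate of 17 and then exchanged for the methylene by a decarboxylative Mannich condensation. The free C4 acid is an advantage: as its carboxylate it shields C4–H from deprotonation, so the cis relationship should survive.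

17 ⇒ 16. Functional-group interconversion only: the chain alkene and the benzyl ester of 16 are removed together by hydrogenation. This makes the geometry of the alkene irrelevant.

16 ⇒ 14 + 15. The bond between the first and second chain carbons is cut as a Wittig olefination. Cutting here puts all stereochemistry into aldehyde 14 and all chain carbons but one into ylide 15; that one carbon is the former carboxyl carbon of 9. A cut further out would require homologating the chiral fragment; a cut at the ring would destroy the C5 centre. The forward step must add a basic ylide to an α-acyloxy aldehyde without touching C5–H, C4–H, the lactone or the ester.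

15 ⇒ 7 ⇒ 5 + 6; 5 ⇒ 4 ⇒ 3 ⇒ 1 + 2. The ylide comes from phosphonium salt 7, made by quaternising triphenylphosphine 6 with bromo ketal 5. The methyl ketone end is the acetone unit of ethyl acetoacetate 1, joined to 1,11-dibromoundecane 2 by C-alkylation, ketonic cleavage (3 → 4) and ketalisation (4 → 5). Carbon count: 3 from the acetone unit plus 11 gives the 14-carbon ylide.

14 ⇒ 13 ⇒ 12 ⇒ 11. The aldehyde is reached from thioester 13 by palladium-catalysed silane reduction, which stops at the aldehyde and spares lactone and benzyl ester. The two carboxyls are told apart in the cis-fused anhydride 11: the carbonyl attached to C5 carries the inductive pull of the ring oxygen and should be the more electrophilic. An oxygen nucleophile delivering the benzyl group would therefore end up on the carboxyl that must become the chain. The plan instead sends a thiol to that carbonyl, giving 12, and benzylates the acid left at C4 afterwards, giving 13, so each carboxyl receives the group it needs in two steps.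

11 ⇒ 10 ⇒ 9 ⇒ 8. The anhydride is the dehydration product of the cis lactone diacid 10, which forms when free isocitric acid 9, liberated from its commercial monopotassium salt 8, is heated. No stereocentre is created anywhere; C4 and C5 of 20 are C3 and C2 of 9.

## Alternatives that were turned down

Alternative 1: The lactone is disconnected at O1–C2 and C2–C3, with the carbonyl carbon supplied as CO between the C5 hydroxyl and the terminal alkyne of the syn homopropargylic alcohol A2. Forward key step: cyclocarbonylation with PdCl2/SnCl2/PPh3 under CO gives A1, the cis α-methylene lactone with a silyloxymethyl group at C4.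
- For: the methylene arrives with the ring, so no enolate is generated next to C4, and the chain can carry its ketone unprotected. On this point it is stronger than the chosen route, which spends two steps and a ketal on the methylene.
- Against: both stereocentres of A2 must first be made by reagent control in an acyclic system. After the key step, the C4 substituent of A1 must be desilylated and oxidised in two stages to the acid. At that stage C4–H is allylic, α to a carbonyl and next to a Michael acceptor, so epimerisation to the trans series or migration of the double bond into the ring is expected exactly where the cis configuration has to survive.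
- Comparison: the chosen route brings C4 in at the carboxylic acid oxidation level, with both centres already fixed, and never oxidises next to the finished methylene lactone.

Alternative 2: The five-membered ring is derived from a six-membered one. The C4–C5 bond is formed by Wolff ring contraction of the diazo keto δ-lactone A4, itself reached through an Achmatowicz-type oxidative ring expansion. Forward key step: irradiation of A4 in aqueous THF expels N2, the chain-bearing carbon migrates with retention, and water captures the rearranged acyl carbon as the C4 carboxyl of A3, which is the same compound as 17.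
- For: it converges on an intermediate of the chosen route, the migrating centre keeps its configuration, and no two carboxyls need to be distinguished. On that last point it is stronger.
- Against: C4 becomes a stereocentre only in the last proton transfer after water has added, so the cis relationship depends on kinetic facial selectivity against the thermodynamic preference. A4 needs an enantioselective carbinol synthesis, oxidative ring expansion, redox adjustment and diazo transfer, which is clearly longer than the route to 14. The α-acyloxy ketone centre of A4 is epimerisable, and a 1,2-hydrogen shift after loss of N2 can compete with ring contraction.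
- Comparison: the chosen route reaches the same acid 17 with both centres inherited and not induced.

Alternative 3: The hydroxy diester A5 is disconnected at the C5–H bond back to the racemic acylsuccinate A6, which a Stetter-type conjugate acylation would assemble in one step. Forward key step: transfer hydrogenation of A6 with one enantiomer of RuCl(p-cymene)(TsDPEN) and HCO2H/NEt3 (or a ketoreductase) while the α-centre epimerises, giving anti-configured A5, from which lactonisation would lead into the cis series.
- For: it is the shortest and most convergent plan, fully catalytic, sets both centres in one step, and needs no Wittig reaction, hydrogenation or carboxyl differentiation. In step economy it is stronger than the chosen route.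
- Against: everything depends on one untested catalyst–substrate match. The ketone of A6 lies between a long n-alkyl chain and an α-branched ester, with no aryl or alkynyl group for the catalyst to recognise, and both the enantioselectivity and the syn/anti sense of such dynamic reductions vary with substrate. An enzyme screen might solve this but cannot be planned on paper.
- Comparison: the chosen route is several steps longer, but its absolute and relative configuration are certain from the start, and its risk lies in chemoselectivity, which can be controlled by conditions.

Key step: step 10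

Assumption: the commercial salt is taken to be monopotassium (2R,3S)-isocitrate 8, and anhydride 11 is assumed to open at the carbonyl attached to the oxygen-bearing carbon, as O-acyl malic anhydrides do.

## Route

Step 1
Reactants: 1 ethyl acetoacetate (ethyl 3-oxobutanoate); 2 1,11-dibromoundecane
Product: 3 ethyl 2-acetyl-13-bromotridecanoate (racemic)
Conditions: K2CO3 (1.5 equiv), acetone, reflux; 2 in threefold excess (recovered)
Reagents that add atoms: none
Why: Acetoacetic ester alkylation: the enolate displaces one bromide by SN2, and the excess of 2 keeps the second bromide from meeting another enolate. The new centre is racemic and is lost in step 2.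

Step 2
Reactants: 3 ethyl 2-acetyl-13-bromotridecanoate
Product: 4 14-bromotetradecan-2-one
Conditions: 48% aq. HBr, AcOH, 100 °C
Reagents that add atoms: none
Why: Ketonic cleavage: acid hydrolysis of the ester gives the β-keto acid, which decarboxylates through the cyclic six-membered transition state. HBr as the acid keeps the primary bromide intact, since any solvolysis is reversed by bromide.

Step 3
Reactants: 4 14-bromotetradecan-2-one
Product: 5 2-(12-bromododecyl)-2-methyl-1,3-dioxolane
Conditions: HOCH2CH2OH, p-TsOH (cat.), toluene, reflux, Dean–Stark
Reagents that add atoms: ethane-1,2-diol, OCCO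
Why: Acid-catalysed ketalisation driven by azeotropic removal of water. The dioxolane hides the methyl ketone from the ylide base of step 10 and from the carboxylation of step 12.

Step 4
Reactants: 5 2-(12-bromododecyl)-2-methyl-1,3-dioxolane; 6 triphenylphosphine
Product: 7 [12-(2-methyl-1,3-dioxolan-2-yl)dodecyl]triphenylphosphonium bromide
Conditions: MeCN, reflux; Et2O trituration; dried in vacuo
Reagents that add atoms: none
Why: SN2 quaternisation of the phosphine by the primary bromide; the ketal is inert under these neutral conditions.

Step 5
Reactants: 8 monopotassium (2R,3S)-isocitrate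
Product: 10 (2R,3S)-5-oxooxolane-2,3-dicarboxylic acid (cis isocitric acid lactone), via free (2R,3S)-isocitric acid 9 (not isolated)
Conditions: 2 M aq. HCl (1.05 equiv), rt; evaporate; melt, 100 °C, 20 mbar; extract into acetone
Reagents that add atoms: none
Why: Protonation frees the triacid, and on heating the hydroxyl closes onto the CH2CO2H carboxyl to give the γ-lactone, the only unstrained ring available. Neither stereocentre is touched, so the threo acid gives the cis-dicarboxy lactone.

Step 6
Reactants: 10 (2R,3S)-5-oxooxolane-2,3-dicarboxylic acid
Product: 11 (3aS,6aR)-3a,6a-dihydrofuro[3,4-b]furan-2,4,6(3H)-trione (the cis-fused cyclic anhydride of 10)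
Conditions: Ac2O, 80 °C; evaporate with toluene
Reagents that add atoms: none
Why: Dehydration of a cis-1,2-dicarboxylic acid to its five-membered cyclic anhydride by acyl exchange with Ac2O; only the cis diacid can close.

Step 7
Reactants: 11 (3aS,6aR)-3a,6a-dihydrofuro[3,4-b]furan-2,4,6(3H)-trione
Product: 12 (2R,3S)-2-[(ethylsulfanyl)carbonyl]-5-oxooxolane-3-carboxylic acid
Conditions: EtSH (1.2 equiv), Et3N (1.05 equiv), CH2Cl2, −40 °C; cold 1 M HCl quench
Reagents that add atoms: ethanethiol, CCS
Why: Thiolysis of a cyclic anhydride. The carbonyl attached to C5 feels the inductive pull of the ring oxygen and should be attacked preferentially, as in the opening of O-acyl malic anhydrides, so the thioester forms on the carboxyl that becomes the chain. Low temperature and a cold acidic quench keep the carboxylate from re-closing and scrambling.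

Step 8
Reactants: 12 (2R,3S)-2-[(ethylsulfanyl)carbonyl]-5-oxooxolane-3-carboxylic acid
Product: 13 benzyl (2R,3S)-2-[(ethylsulfanyl)carbonyl]-5-oxooxolane-3-carboxylate
Conditions: BnOC(=NH)CCl3 (1.5 equiv), CH2Cl2/cyclohexane, rt
Reagents that add atoms: benzyl 2,2,2-trichloroacetimidate, ClC(Cl)(Cl)C(=N)OCc1ccccc1
Why: Esterification with a trichloroacetimidate: the acid protonates the imidate and the carboxylate takes up the benzyl group. No base is present, so the neighbouring carboxylate cannot expel the thiol and neither α-centre is at risk.

Step 9
Reactants: 13 benzyl (2R,3S)-2-[(ethylsulfanyl)carbonyl]-5-oxooxolane-3-carboxylate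
Product: 14 benzyl (2R,3S)-2-formyl-5-oxooxolane-3-carboxylate
Conditions: Et3SiH (3 equiv), 10% Pd/C (5 mol%), acetone, rt, Ar; filter, evaporate, use at once
Reagents that add atoms: none
Why: Fukuyama reduction: the C–S bond adds oxidatively to palladium, the silane delivers hydride, and reductive elimination releases the aldehyde. Lactone and benzyl ester are not attacked under these hydrogen-free neutral conditions, and the labile α-acyloxy aldehyde is not chromatographed.

Step 10
Reactants: 7 [12-(2-methyl-1,3-dioxolan-2-yl)dodecyl]triphenylphosphonium bromide; 14 benzyl (2R,3S)-2-formyl-5-oxooxolane-3-carboxylate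
Product: 16 benzyl (2S,3S)-2-[(1Z)-13-(2-methyl-1,3-dioxolan-2-yl)tridec-1-en-1-yl]-5-oxooxolane-3-carboxylate, via phosphonium ylide 15 (not isolated)
Conditions: 7 (1.1 equiv), KN(SiMe3)2 (1.05 equiv), THF, −78 → 0 °C; ylide added slowly to 14, THF, −78 → −20 °C; aq. NH4Cl
Reagents that add atoms: none
Why: The lithium-free ylide 15 adds through carbon to the aldehyde carbonyl of 14 in an asynchronous [2+2] cycloaddition, and the resulting cis-oxaphosphetane collapses by syn cycloreversion to the (Z)-alkene and triphenylphosphine oxide; this forms the bond between the first and second chain carbons. The closest known reaction type is the salt-free Wittig olefination of 5-oxooxolane-2-carbaldehydes and other α-oxygenated aldehydes with non-stabilised alkylidenephosphoranes. No ring is closed and no stereocentre is formed; the alkene geometry is irrelevant because step 11 removes it. The step needs chemoselectivity and configurational integrity: the aldehyde, activated by the α-oxygen, is far more electrophilic than the lactone or the benzyl ester and should be the only carbonyl attacked at −78 °C. The acidic sites are C5–H (α to the aldehyde) and C4–H (α to the ester, with the lactone oxygen as β-leaving group), so the ylide is kept from acting as a base by slow addition to the aldehyde, by using no excess of KN(SiMe3)2 and by a cold quench. The dioxolane keeps the remote ketone out of the reaction and is stable to the basic medium.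

Step 11
Reactants: 16 benzyl (2S,3S)-2-[(1Z)-13-(2-methyl-1,3-dioxolan-2-yl)tridec-1-en-1-yl]-5-oxooxolane-3-carboxylate
Product: 17 (2S,3S)-2-[13-(2-methyl-1,3-dioxolan-2-yl)tridecyl]-5-oxooxolane-3-carboxylic acid
Conditions: H2 (1 atm), 10% Pd/C, EtOAc, rt
Reagents that add atoms: none
Why: Heterogeneous hydrogenation saturates the disubstituted alkene and hydrogenolyses the benzyl ester in the same operation. Ketal, lactone and both stereocentres are untouched under neutral conditions.

Step 12
Reactants: 17 (2S,3S)-2-[13-(2-methyl-1,3-dioxolan-2-yl)tridecyl]-5-oxooxolane-3-carboxylic acid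
Product: 18 (2S,3S,4R)-2-[13-(2-methyl-1,3-dioxolan-2-yl)tridecyl]-5-oxooxolane-3,4-dicarboxylic acid (crude; the new malonic-type centre is labile)
Conditions: MeOMgOCO2Me (2 M in DMF, excess), 130 °C; cold 1 M HCl to pH 3, EtOAc, 0 °C, fast extraction
Reagents that add atoms: methoxymagnesium methyl carbonate, CO[Mg]OC(=O)OC
Why: Carboxylation of the lactone α-carbon with MeOMgOCO2Me: the substrate reacts as its magnesium carboxylate, which shields C4–H, and the C3 enolate is carboxylated and held as a magnesium chelate that drives the equilibrium. The basic medium leaves the dioxolane intact, and the new centre is lost in step 13.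

Step 13
Reactants: 18 (2S,3S,4R)-2-[13-(2-methyl-1,3-dioxolan-2-yl)tridecyl]-5-oxooxolane-3,4-dicarboxylic acid
Product: 19 (2S,3S)-4-methylidene-2-[13-(2-methyl-1,3-dioxolan-2-yl)tridecyl]-5-oxooxolane-3-carboxylic acid
Conditions: 37% aq. CH2O, PhNHMe, NaOAc, AcOH, rt
Reagents that add atoms: formaldehyde, C=O
Why: Decarboxylative Mannich methylenation: the malonic half-acid condenses with the iminium ion from formaldehyde and N-methylaniline, and the adduct loses CO2 and the amine to give the exocyclic alkene. The buffered acidic medium at room temperature avoids both C4 epimerisation and migration of the double bond into the ring.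

Step 14
Reactants: 19 (2S,3S)-4-methylidene-2-[13-(2-methyl-1,3-dioxolan-2-yl)tridecyl]-5-oxooxolane-3-carboxylic acid
Product: 20 allo-pertusaric acid, (2S,3S)-4-methylidene-5-oxo-2-(14-oxopentadecyl)oxolane-3-carboxylic acid
Conditions: 1 M aq. HCl, THF, rt
Reagents that add atoms: water, O
Why: Acid-catalysed hydrolysis of the dioxolane through the oxocarbenium ion. The α-methylene lactone and the carboxylic acid are stable to dilute aqueous acid; base is avoided because it would isomerise the alkene.

## Compound list

1 | ethyl acetoacetate | CCOC(=O)CC(C)=O | starting material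
2 | 1,11-dibromoundecane | BrCCCCCCCCCCCBr | starting material
3 | ethyl 2-acetyl-13-bromotridecanoate (racemic) | CCOC(=O)C(CCCCCCCCCCCBr)C(C)=O | intermediate
4 | 14-bromotetradecan-2-one | CC(=O)CCCCCCCCCCCCBr | intermediate
5 | 2-(12-bromododecyl)-2-methyl-1,3-dioxolane | CC1(CCCCCCCCCCCCBr)OCCO1 | intermediate
6 | triphenylphosphine | c1ccc(cc1)P(c1ccccc1)c1ccccc1 | starting material
7 | [12-(2-methyl-1,3-dioxolan-2-yl)dodecyl]triphenylphosphonium bromide | CC1(CCCCCCCCCCCC[P+](c2ccccc2)(c2ccccc2)c2ccccc2)OCCO1.[Br-] | intermediate
8 | monopotassium (2R,3S)-isocitrate | O[C@@H](C(=O)[O-])[C@H](CC(=O)O)C(=O)O.[K+] | starting material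
9 | (2R,3S)-isocitric acid, (1R,2S)-1-hydroxypropane-1,2,3-tricarboxylic acid | O[C@@H](C(=O)O)[C@H](CC(=O)O)C(=O)O | intermediate
10 | (2R,3S)-5-oxooxolane-2,3-dicarboxylic acid (cis) | C1C(=O)O[C@@H](C(=O)O)[C@H]1C(=O)O | intermediate
11 | (3aS,6aR)-3a,6a-dihydrofuro[3,4-b]furan-2,4,6(3H)-trione | C1C(=O)O[C@@H]2[C@H]1C(=O)OC2=O | intermediate
12 | (2R,3S)-2-[(ethylsulfanyl)carbonyl]-5-oxooxolane-3-carboxylic acid | C1C(=O)O[C@@H](C(=O)SCC)[C@H]1C(=O)O | intermediate
13 | benzyl (2R,3S)-2-[(ethylsulfanyl)carbonyl]-5-oxooxolane-3-carboxylate | C1C(=O)O[C@@H](C(=O)SCC)[C@H]1C(=O)OCc2ccccc2 | intermediate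
14 | benzyl (2R,3S)-2-formyl-5-oxooxolane-3-carboxylate | C1C(=O)O[C@@H](C=O)[C@H]1C(=O)OCc2ccccc2 | intermediate
15 | [12-(2-methyl-1,3-dioxolan-2-yl)dodecylidene]triphenylphosphorane | CC1(CCCCCCCCCCCC=P(c2ccccc2)(c2ccccc2)c2ccccc2)OCCO1 | intermediate
16 | benzyl (2S,3S)-2-[(1Z)-13-(2-methyl-1,3-dioxolan-2-yl)tridec-1-en-1-yl]-5-oxooxolane-3-carboxylate | C1C(=O)O[C@@H](/C=C\CCCCCCCCCCCC2(C)OCCO2)[C@H]1C(=O)OCc3ccccc3 | intermediate
17 | (2S,3S)-2-[13-(2-methyl-1,3-dioxolan-2-yl)tridecyl]-5-oxooxolane-3-carboxylic acid | C1C(=O)O[C@@H](CCCCCCCCCCCCCC2(C)OCCO2)[C@H]1C(=O)O | intermediate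
18 | (2S,3S,4R)-2-[13-(2-methyl-1,3-dioxolan-2-yl)tridecyl]-5-oxooxolane-3,4-dicarboxylic acid | OC(=O)[C@@H]1C(=O)O[C@@H](CCCCCCCCCCCCCC2(C)OCCO2)[C@H]1C(=O)O | intermediate
19 | (2S,3S)-4-methylidene-2-[13-(2-methyl-1,3-dioxolan-2-yl)tridecyl]-5-oxooxolane-3-carboxylic acid | C=C1C(=O)O[C@@H](CCCCCCCCCCCCCC2(C)OCCO2)[C@H]1C(=O)O | intermediate
20 | allo-pertusaric acid, (2S,3S)-4-methylidene-5-oxo-2-(14-oxopentadecyl)oxolane-3-carboxylic acid | C=C1C(=O)O[C@@H](CCCCCCCCCCCCCC(C)=O)[C@H]1C(=O)O | target

## Step count and least certain steps

Total step count: 14. Longest linear sequence: 10 steps (steps 5–14, from 8); the chain branch (steps 1–4) joins at step 10.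

Step 10 (key step). The most likely failure is the ylide acting as a base instead of a nucleophile. Deprotonation at C5 of the α-acyloxy aldehyde would erode the cis relationship, and deprotonation at C4 would trigger β-elimination of the lactone carboxylate and open the ring. Partial hydration of the labile aldehyde before the coupling would also consume ylide. Fallback: a non-basic organochromium alkylidenation in place of the ylide, setting out from bromide 5 and aldehyde 14 and returning to the route at 17. Kornblum oxidation of 5 (DMSO, NaHCO3, catalytic NaI, 110 °C) should give 12-(2-methyl-1,3-dioxolan-2-yl)dodecanal F1. Hydrazine hydrate in EtOH converts it into (E)-[12-(2-methyl-1,3-dioxolan-2-yl)dodecylidene]hydrazine F2, and I2/Et3N in Et2O turns this into the geminal diiodide 2-(12,12-diiodododecyl)-2-methyl-1,3-dioxolane F3. Takai–Utimoto olefination of 14 with F3 and CrCl2 (divalent chromium, THF/DMF, rt) should give benzyl (2S,3S)-2-[(1E)-13-(2-methyl-1,3-dioxolan-2-yl)tridec-1-en-1-yl]-5-oxooxolane-3-carboxylate F4. This forms the same bond without any basic carbanion, and hydrogenation as in step 11 gives 17.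

Step 7. The risk is loss of regiocontrol: the reactive thiolate may attack the other anhydride carbonyl, or the ring-opened carboxylate may re-close and equilibrate, so that the thioester ends up on the wrong carboxyl. Fallback: a slower, neutral alcoholysis with a temporary ester, setting out from anhydride 11 and returning at 13. Allyl alcohol (neat, rt, no base) should give (2R,3S)-5-oxo-2-[(prop-2-en-1-yloxy)carbonyl]oxolane-3-carboxylic acid F5, which cannot revert. Benzyl 2,2,2-trichloroacetimidate then gives 3-benzyl 2-(prop-2-en-1-yl) (2R,3S)-5-oxooxolane-2,3-dicarboxylate F6. Pd(PPh3)4/morpholine removes the allyl group to give (2R,3S)-3-[(benzyloxy)carbonyl]-5-oxooxolane-2-carboxylic acid F7, and EtSH with EDC·HCl and catalytic DMAP converts this acid into thioester 13.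

Step 12 (with step 13). Three processes threaten this step: epimerisation at C4 to the trans series or β-elimination during long heating in a strongly basic medium, and loss of the dioxolane in the acidic work-up, after which the free methyl ketone could compete in the Mannich step. Fallback: a low-temperature dianion methylenation, setting out from 17 and returning at 19. LiN(iPr)2 (2.2 equiv, THF, −78 °C) forms the carboxylate–lactone enolate, and dimethyl(methylidene)ammonium iodide should give (2S,3S,4R)-4-[(dimethylamino)methyl]-2-[13-(2-methyl-1,3-dioxolan-2-yl)tridecyl]-5-oxooxolane-3-carboxylic acid F8. MeI in MeOH quaternises it to {(3R,4S,5S)-4-carboxy-5-[13-(2-methyl-1,3-dioxolan-2-yl)tridecyl]-2-oxooxolan-3-yl}methyl-trimethylammonium iodide F9, and aqueous NaHCO3 eliminates trimethylamine to give 19. The configuration at the aminomethyl carbon is immaterial.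

Step 11. The C5–O bond of 16 is allylic, so hydrogenolytic opening of the lactone on palladium can compete with saturation of the alkene. Fallback: separate the two reductions, setting out from 16 and returning at 17. Diimide (TsNHNH2, NaOAc, DME/H2O, 80 °C) reduces only the C=C bond and should give benzyl (2S,3S)-2-[13-(2-methyl-1,3-dioxolan-2-yl)tridecyl]-5-oxooxolane-3-carboxylate F10. Its benzyl ester is then hydrogenolysed (H2, Pd/C, EtOAc) to 17, with no allylic C–O bond left.

## Further compounds

F1 | step 10 | 12-(2-methyl-1,3-dioxolan-2-yl)dodecanal | CC1(CCCCCCCCCCCC=O)OCCO1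
F2 | step 10 | (E)-[12-(2-methyl-1,3-dioxolan-2-yl)dodecylidene]hydrazine | CC1(CCCCCCCCCCC/C=N/N)OCCO1
F3 | step 10 | 2-(12,12-diiodododecyl)-2-methyl-1,3-dioxolane | CC1(CCCCCCCCCCCC(I)I)OCCO1
F4 | step 10 | benzyl (2S,3S)-2-[(1E)-13-(2-methyl-1,3-dioxolan-2-yl)tridec-1-en-1-yl]-5-oxooxolane-3-carboxylate | C1C(=O)O[C@@H](/C=C/CCCCCCCCCCCC2(C)OCCO2)[C@H]1C(=O)OCc3ccccc3
F5 | step 7 | (2R,3S)-5-oxo-2-[(prop-2-en-1-yloxy)carbonyl]oxolane-3-carboxylic acid | C1C(=O)O[C@@H](C(=O)OCC=C)[C@H]1C(=O)O
F6 | step 7 | 3-benzyl 2-(prop-2-en-1-yl) (2R,3S)-5-oxooxolane-2,3-dicarboxylate | C1C(=O)O[C@@H](C(=O)OCC=C)[C@H]1C(=O)OCc2ccccc2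
F7 | step 7 | (2R,3S)-3-[(benzyloxy)carbonyl]-5-oxooxolane-2-carboxylic acid | C1C(=O)O[C@@H](C(=O)O)[C@H]1C(=O)OCc2ccccc2
F8 | step 12 | (2S,3S,4R)-4-[(dimethylamino)methyl]-2-[13-(2-methyl-1,3-dioxolan-2-yl)tridecyl]-5-oxooxolane-3-carboxylic acid | CN(C)C[C@@H]1C(=O)O[C@@H](CCCCCCCCCCCCCC2(C)OCCO2)[C@H]1C(=O)O
F9 | step 12 | {(3R,4S,5S)-4-carboxy-5-[13-(2-methyl-1,3-dioxolan-2-yl)tridecyl]-2-oxooxolan-3-yl}methyl-trimethylammonium iodide | C[N+](C)(C)C[C@@H]1C(=O)O[C@@H](CCCCCCCCCCCCCC2(C)OCCO2)[C@H]1C(=O)O.[I-]
F10 | step 11 | benzyl (2S,3S)-2-[13-(2-methyl-1,3-dioxolan-2-yl)tridecyl]-5-oxooxolane-3-carboxylate | C1C(=O)O[C@@H](CCCCCCCCCCCCCC2(C)OCCO2)[C@H]1C(=O)OCc3ccccc3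
A1 | alternative 1 | (4R,5S)-4-({[tert-butyl(dimethyl)silyl]oxy}methyl)-3-methylidene-5-(14-oxopentadecyl)oxolan-2-one | C=C1C(=O)O[C@@H](CCCCCCCCCCCCCC(C)=O)[C@H]1CO[Si](C)(C)C(C)(C)C
A2 | alternative 1 | (16S,17R)-17-({[tert-butyl(dimethyl)silyl]oxy}methyl)-16-hydroxynonadec-18-yn-2-one | O[C@@H](CCCCCCCCCCCCCC(C)=O)[C@H](C#C)CO[Si](C)(C)C(C)(C)C
A3 | alternative 2 | (2S,3S)-2-[13-(2-methyl-1,3-dioxolan-2-yl)tridecyl]-5-oxooxolane-3-carboxylic acid (identical with 17) | C1C(=O)O[C@@H](CCCCCCCCCCCCCC2(C)OCCO2)[C@H]1C(=O)O
A4 | alternative 2 | (6S)-4-diazo-6-[13-(2-methyl-1,3-dioxolan-2-yl)tridecyl]oxane-2,5-dione | O=C1CC(=[N+]=[N-])C(=O)[C@H](CCCCCCCCCCCCCC2(C)OCCO2)O1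
A5 | alternative 3 | dibenzyl (2S)-2-[(1S)-1-hydroxy-14-(2-methyl-1,3-dioxolan-2-yl)tetradecyl]butanedioate | O[C@@H](CCCCCCCCCCCCCC1(C)OCCO1)[C@H](CC(=O)OCc1ccccc1)C(=O)OCc1ccccc1
A6 | alternative 3 | dibenzyl 2-[14-(2-methyl-1,3-dioxolan-2-yl)tetradecanoyl]butanedioate (racemic) | O=C(CCCCCCCCCCCCCC1(C)OCCO1)C(CC(=O)OCc1ccccc1)C(=O)OCc1ccccc1
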